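**Retrosynthetic overview**
1. Target 22 ⇐ selective O-acetylation of the benzylic alcohol of triol 21 ⇐ one-pot removal of two MOM ethers and one TBS ether from 20.
2. Key disconnection (new reaction): the diaryl ether C–O bond and the ring-A C–CO2Me bond of 20 are made together by insertion of aryne 18 into the ArO–C(=O)OMe bond of aryl methyl carbonate 8.
3. Ring-B carbonate 8 ⇐ 2-hydroxy-4-methoxybenzaldehyde 1 (MOM ether, Dakin oxidation, ortho-formylation, reduction, silylation, carbonate).
4. Ring-A aryne precursor 17 ⇐ orcinol 9 (mono-MOM ether, carbamate, directed ortho-silylation, carbamate-to-triflate exchange).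
5. No ring is formed: both benzene rings are bought and only substituents are installed.

Assumption: the target has no stereocentre and no configurationally stable axis (the diaryl ether has too few ortho groups to stop rotation), so "single enantiomer" means the one achiral compound and no stereocontrol is needed.

**Route**

Step 1
Reactants: 1 2-hydroxy-4-methoxybenzaldehyde
Product: 2 4-methoxy-2-(methoxymethoxy)benzaldehyde
Conditions: MOMCl, i-Pr2NEt, CH2Cl2, 0 °C to rt
Reagents that add atoms: chloromethyl methyl ether (MOMCl), COCCl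
Why: O-alkylation of the phenol (MOM protection) gives an acetal ether that survives the oxidative, basic and organometallic steps and is removed by acid at the end.

Step 2
Reactants: 2 4-methoxy-2-(methoxymethoxy)benzaldehyde
Product: 4 4-methoxy-2-(methoxymethoxy)phenol, via aryl formate 3 (not isolated)
Conditions: mCPBA, CH2Cl2, 0 °C to rt; then K2CO3 (cat.), MeOH, rt
Reagents that add atoms: meta-chloroperoxybenzoic acid (mCPBA), O=C(OO)c1cccc(Cl)c1
Why: Baeyer–Villiger (Dakin-type) oxidation in which the electron-rich 2,4-dialkoxyaryl group migrates in preference to H, followed by base-catalysed methanolysis of the formate.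

Step 3
Reactants: 4 4-methoxy-2-(methoxymethoxy)phenol
Product: 5 2-hydroxy-5-methoxy-3-(methoxymethoxy)benzaldehyde
Conditions: MgCl2, Et3N, (CH2O)n, THF, reflux
Reagents that add atoms: paraformaldehyde (as formaldehyde), C=O
Why: Magnesium-mediated ortho-formylation (Casnati–Skattebøl) delivers formaldehyde only ortho to the free OH, where a single site is open (para is blocked by OMe), and excess formaldehyde acts as hydride acceptor to give the aldehyde.

Step 4
Reactants: 5 2-hydroxy-5-methoxy-3-(methoxymethoxy)benzaldehyde
Product: 6 2-(hydroxymethyl)-4-methoxy-6-(methoxymethoxy)phenol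
Conditions: NaBH4, MeOH, 0 °C
Reagents that add atoms: none
Why: Borohydride reduction of the aldehyde, the only reducible group present.

Step 5
Reactants: 6 2-(hydroxymethyl)-4-methoxy-6-(methoxymethoxy)phenol
Product: 7 2-(tert-butyldimethylsilyloxymethyl)-4-methoxy-6-(methoxymethoxy)phenol
Conditions: TBSCl (1.05 equiv), imidazole, CH2Cl2, 0 °C
Reagents that add atoms: tert-butyldimethylsilyl chloride (TBSCl), CC(C)(C)[Si](C)(C)Cl
Why: Silylation is much faster at the primary benzylic alcohol than at the di-ortho-substituted phenol, and the silyloxy group (a poor leaving group) prevents o-quinone methide formation when the phenoxide is generated later.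

Step 6
Reactants: 7 2-(tert-butyldimethylsilyloxymethyl)-4-methoxy-6-(methoxymethoxy)phenol
Product: 8 2-(tert-butyldimethylsilyloxymethyl)-4-methoxy-6-(methoxymethoxy)phenyl methyl carbonate
Conditions: ClCO2Me, Et3N, DMAP (cat.), CH2Cl2, 0 °C
Reagents that add atoms: methyl chloroformate, COC(=O)Cl
Why: O-acylation of the phenol with a chloroformate gives the aryl methyl carbonate, which is both the masked aryloxide and the CO2Me donor for step 11.

Step 7
Reactants: 9 orcinol (5-methylbenzene-1,3-diol)
Product: 10 3-(methoxymethoxy)-5-methylphenol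
Conditions: MOMCl (1.0 equiv), i-Pr2NEt, CH2Cl2, 0 °C to rt
Reagents that add atoms: chloromethyl methyl ether (MOMCl), COCCl
Why: Statistical mono-etherification of the symmetrical diol with one equivalent of MOMCl; the mono-ether is separated from recyclable diol and bis-ether.

Step 8
Reactants: 10 3-(methoxymethoxy)-5-methylphenol
Product: 11 3-(methoxymethoxy)-5-methylphenyl isopropylcarbamate
Conditions: i-PrNCO, Et3N (cat.), CH2Cl2, rt
Reagents that add atoms: isopropyl isocyanate, CC(C)N=C=O
Why: Addition of the phenol to the isocyanate gives an N-isopropyl carbamate, a strong directed-metalation group that is later removed under mild base.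

Step 9
Reactants: 11 3-(methoxymethoxy)-5-methylphenyl isopropylcarbamate
Product: 15 3-(methoxymethoxy)-5-methyl-2-(trimethylsilyl)phenyl isopropylcarbamate, via N-silyl carbamate 12 (not isolated), via aryllithium 13 (not isolated), via ring-silylated N-silyl carbamate 14 (not isolated)
Conditions: TBSOTf, TMEDA, Et2O, 0 °C to rt; n-BuLi, TMEDA, −78 °C; TMSCl, −78 °C to rt; aq. NaHSO4
Reagents that add atoms: chlorotrimethylsilane (TMSCl), C[Si](C)(C)Cl; tert-butyldimethylsilyl triflate, CC(C)(C)[Si](C)(C)OS(=O)(=O)C(F)(F)F (adds only the transient N-silyl group of 12–14)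
Why: Directed ortho-metalation (Snieckus type): after in-situ N-silylation, n-BuLi/TMEDA removes the proton flanked by the carbamate and the OMOM group (cooperative direction), TMSCl traps the aryllithium and the acidic work-up cleaves the N–Si bond.

Step 10
Reactants: 15 3-(methoxymethoxy)-5-methyl-2-(trimethylsilyl)phenyl isopropylcarbamate
Product: 17 3-(methoxymethoxy)-5-methyl-2-(trimethylsilyl)phenyl trifluoromethanesulfonate, via silylphenol 16 (not isolated)
Conditions: DBU, Et2NH, MeCN, 40 °C; then PhNTf2, rt
Reagents that add atoms: N-phenylbis(trifluoromethanesulfonimide) (PhNTf2), O=S(=O)(N(c1ccccc1)S(=O)(=O)C(F)(F)F)C(F)(F)F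
Why: E1cB cleavage of the N–H carbamate (the isocyanate is trapped by Et2NH) and O-triflation of the phenoxide in the same pot give the Kobayashi-type ortho-silylaryl triflate aryne precursor.

Step 11
Reactants: 8 2-(tert-butyldimethylsilyloxymethyl)-4-methoxy-6-(methoxymethoxy)phenyl methyl carbonate; 17 3-(methoxymethoxy)-5-methyl-2-(trimethylsilyl)phenyl trifluoromethanesulfonate
Product: 20 methyl 2-[2-(tert-butyldimethylsilyloxymethyl)-4-methoxy-6-(methoxymethoxy)phenoxy]-6-(methoxymethoxy)-4-methylbenzoate, via aryne 18 (not isolated), via arylpotassium 19 (not isolated)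
Conditions: KF, 18-crown-6, THF, 0 °C to rt, slow addition of 17 (1.5 equiv)
Reagents that add atoms: none
Why: Proposed new method: fluoride-triggered insertion of an aryne into the ArO–C(=O)OMe bond of an aryl methyl carbonate, run as an aryloxide-relay chain – a trace of aryloxide freed from 8 by fluoride adds to aryne 18 at the carbon remote from the OMOM group (the usual inductive/distortion control of 3-alkoxyarynes), the aryl anion 19 flanked by two oxygens attacks the carbonate C=O of another molecule of 8, and the tetrahedral intermediate expels ArO− (a far better leaving group than MeO−), giving ester 20 and regenerating the chain-carrying aryloxide, so the diaryl ether C–O bond and the C–CO2Me bond form together with the 1,2,3-pattern fixed; the closest known reaction types are aryne σ-insertions with acyl transfer (into N–C(=O) bonds of amides and ureas and C–C bonds of β-keto esters) and three-component aryne/nucleophile/CO2 couplings.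

Step 12
Reactants: 20 methyl 2-[2-(tert-butyldimethylsilyloxymethyl)-4-methoxy-6-(methoxymethoxy)phenoxy]-6-(methoxymethoxy)-4-methylbenzoate
Product: 21 methyl 2-hydroxy-6-[2-hydroxy-6-(hydroxymethyl)-4-methoxyphenoxy]-4-methylbenzoate
Conditions: HCl (1.25 M in MeOH), 0 °C to rt
Reagents that add atoms: none
Why: Acid-catalysed acetal exchange and silyl ether methanolysis cleave both aryl MOM ethers and the primary TBS ether, methanol traps the formaldehyde unit as dimethoxymethane so it cannot attack the electron-rich rings, and the hindered methyl ester is unaffected.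

Step 13
Reactants: 21 methyl 2-hydroxy-6-[2-hydroxy-6-(hydroxymethyl)-4-methoxyphenoxy]-4-methylbenzoate
Product: 22 Betaethrin A (methyl 2-[2-(acetoxymethyl)-6-hydroxy-4-methoxyphenoxy]-6-hydroxy-4-methylbenzoate)
Conditions: Novozym 435 (CAL-B), vinyl acetate, MTBE, 35 °C
Reagents that add atoms: vinyl acetate, C=COC(C)=O
Why: Lipase-catalysed irreversible transesterification acylates the primary benzylic alcohol but not phenols, so only the CH2OH group is acetylated.

**Compound list**
1 | 2-hydroxy-4-methoxybenzaldehyde | COc1ccc(C=O)c(O)c1 | starting material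
2 | 4-methoxy-2-(methoxymethoxy)benzaldehyde | COCOc1cc(OC)ccc1C=O | intermediate
3 | 4-methoxy-2-(methoxymethoxy)phenyl formate | COCOc1cc(OC)ccc1OC=O | intermediate (not isolated)
4 | 4-methoxy-2-(methoxymethoxy)phenol | COCOc1cc(OC)ccc1O | intermediate
5 | 2-hydroxy-5-methoxy-3-(methoxymethoxy)benzaldehyde | COCOc1cc(OC)cc(C=O)c1O | intermediate
6 | 2-(hydroxymethyl)-4-methoxy-6-(methoxymethoxy)phenol | COCOc1cc(OC)cc(CO)c1O | intermediate
7 | 2-(tert-butyldimethylsilyloxymethyl)-4-methoxy-6-(methoxymethoxy)phenol | COCOc1cc(OC)cc(CO[Si](C)(C)C(C)(C)C)c1O | intermediate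
8 | 2-(tert-butyldimethylsilyloxymethyl)-4-methoxy-6-(methoxymethoxy)phenyl methyl carbonate | COCOc1cc(OC)cc(CO[Si](C)(C)C(C)(C)C)c1OC(=O)OC | intermediate
9 | orcinol (5-methylbenzene-1,3-diol) | Cc1cc(O)cc(O)c1 | starting material
10 | 3-(methoxymethoxy)-5-methylphenol | COCOc1cc(C)cc(O)c1 | intermediate
11 | 3-(methoxymethoxy)-5-methylphenyl isopropylcarbamate | COCOc1cc(C)cc(OC(=O)NC(C)C)c1 | intermediate
12 | 3-(methoxymethoxy)-5-methylphenyl N-(tert-butyldimethylsilyl)-N-isopropylcarbamate | COCOc1cc(C)cc(OC(=O)N(C(C)C)[Si](C)(C)C(C)(C)C)c1 | intermediate (not isolated)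
13 | 2-lithio-3-(methoxymethoxy)-5-methylphenyl N-(tert-butyldimethylsilyl)-N-isopropylcarbamate | COCOc1cc(C)cc(OC(=O)N(C(C)C)[Si](C)(C)C(C)(C)C)c1[Li] | intermediate (not isolated)
14 | 3-(methoxymethoxy)-5-methyl-2-(trimethylsilyl)phenyl N-(tert-butyldimethylsilyl)-N-isopropylcarbamate | COCOc1cc(C)cc(OC(=O)N(C(C)C)[Si](C)(C)C(C)(C)C)c1[Si](C)(C)C | intermediate (not isolated)
15 | 3-(methoxymethoxy)-5-methyl-2-(trimethylsilyl)phenyl isopropylcarbamate | COCOc1cc(C)cc(OC(=O)NC(C)C)c1[Si](C)(C)C | intermediate
16 | 3-(methoxymethoxy)-5-methyl-2-(trimethylsilyl)phenol | COCOc1cc(C)cc(O)c1[Si](C)(C)C | intermediate (not isolated)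
17 | 3-(methoxymethoxy)-5-methyl-2-(trimethylsilyl)phenyl trifluoromethanesulfonate | COCOc1cc(C)cc(OS(=O)(=O)C(F)(F)F)c1[Si](C)(C)C | intermediate
18 | 3-(methoxymethoxy)-5-methylbenzyne (1,2-didehydro-3-(methoxymethoxy)-5-methylbenzene) | COCOC1=CC(C)=CC#C1 | intermediate (not isolated)
19 | [2-(2-(tert-butyldimethylsilyloxymethyl)-4-methoxy-6-(methoxymethoxy)phenoxy)-6-(methoxymethoxy)-4-methylphenyl]potassium | COCOc1cc(C)cc(Oc2c(OCOC)cc(OC)cc2CO[Si](C)(C)C(C)(C)C)c1[K] | intermediate (not isolated)
20 | methyl 2-[2-(tert-butyldimethylsilyloxymethyl)-4-methoxy-6-(methoxymethoxy)phenoxy]-6-(methoxymethoxy)-4-methylbenzoate | COC(=O)c1c(OCOC)cc(C)cc1Oc1c(OCOC)cc(OC)cc1CO[Si](C)(C)C(C)(C)C | intermediate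
21 | methyl 2-hydroxy-6-[2-hydroxy-6-(hydroxymethyl)-4-methoxyphenoxy]-4-methylbenzoate | COC(=O)c1c(O)cc(C)cc1Oc1c(O)cc(OC)cc1CO | intermediate
22 | Betaethrin A (methyl 2-[2-(acetoxymethyl)-6-hydroxy-4-methoxyphenoxy]-6-hydroxy-4-methylbenzoate; achiral) | COC(=O)c1c(O)cc(C)cc1Oc1c(O)cc(OC)cc1COC(C)=O | target

**Step count and risks**

Total step count: 13 (steps 1–6 for ring B, steps 7–10 for ring A, steps 11–13 after convergence).
Longest linear sequence: 9 steps (1 → 2 → 4 → 5 → 6 → 7 → 8 → 20 → 21 → 22).

The three steps most likely to fail: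

Step 11 (the proposed new aryne insertion). The likely failure modes are protonation of the aryl anion 19 before acyl transfer (giving the diaryl ether without CO2Me), capture of the aryne by fluoride, and loss of the TBS group. The fallback uses known cross-coupling chemistry and separates the C–O bond formation from the ester. It sets out from phenol 7 and from purchased methyl 2,6-dihydroxy-4-methylbenzoate (purchased) F1. F1 is mono-protected with MOMCl and i-Pr2NEt (the second OH stays hydrogen-bonded to the ester and does not react) to give methyl 2-hydroxy-6-(methoxymethoxy)-4-methylbenzoate F2. Triflation of F2 (Tf2O, pyridine, CH2Cl2, 0 °C) gives methyl 2-(methoxymethoxy)-4-methyl-6-(trifluoromethylsulfonyloxy)benzoate F3. Palladium-catalysed diaryl ether coupling of F3 with 7 (Pd(OAc)2, t-BuXPhos, K3PO4, toluene, 100 °C) then gives 20, where the fallback comes back to the route.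

Step 12 (one-pot acid deprotection). The freed, resorcinol-like ring B may be attacked by formaldehyde equivalents, or the benzylic alcohol may be converted into its methyl ether. The fallback changes the order so that the acetate is installed before the phenols are unmasked. It sets out from 20: buffered desilylation (TBAF, AcOH, THF) gives methyl 2-[2-(hydroxymethyl)-4-methoxy-6-(methoxymethoxy)phenoxy]-6-(methoxymethoxy)-4-methylbenzoate F4. Acetylation (Ac2O, pyridine, 0 °C) gives methyl 2-[2-(acetoxymethyl)-4-methoxy-6-(methoxymethoxy)phenoxy]-6-(methoxymethoxy)-4-methylbenzoate F5. Brief treatment of F5 with wet TFA in CH2Cl2 at 0 °C cleaves both aryl MOM ethers without touching the acetate and comes back to the route at 22, bypassing 21 and step 13.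

Step 13 (enzymatic acetylation). The benzylic alcohol sits next to a bulky aryloxy group and may be a poor lipase substrate. The fallback replaces selective acylation by selective deacylation. It sets out from 21: exhaustive acetylation (Ac2O, pyridine, DMAP) gives methyl 2-acetoxy-6-[2-acetoxy-6-(acetoxymethyl)-4-methoxyphenoxy]-4-methylbenzoate F6. Aminolysis of only the two aryl acetates of F6 with pyrrolidine (2.2 equiv, CH2Cl2, 0 °C; aryl acetates react far faster than the alkyl acetate and the methyl ester) comes back to the route at 22.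

**Further compounds**
F1 | step 11 | methyl 2,6-dihydroxy-4-methylbenzoate (purchased) | COC(=O)c1c(O)cc(C)cc1O
F2 | step 11 | methyl 2-hydroxy-6-(methoxymethoxy)-4-methylbenzoate | COC(=O)c1c(O)cc(C)cc1OCOC
F3 | step 11 | methyl 2-(methoxymethoxy)-4-methyl-6-(trifluoromethylsulfonyloxy)benzoate | COC(=O)c1c(OCOC)cc(C)cc1OS(=O)(=O)C(F)(F)F
F4 | step 12 | methyl 2-[2-(hydroxymethyl)-4-methoxy-6-(methoxymethoxy)phenoxy]-6-(methoxymethoxy)-4-methylbenzoate | COC(=O)c1c(OCOC)cc(C)cc1Oc1c(OCOC)cc(OC)cc1CO
F5 | step 12 | methyl 2-[2-(acetoxymethyl)-4-methoxy-6-(methoxymethoxy)phenoxy]-6-(methoxymethoxy)-4-methylbenzoate | COC(=O)c1c(OCOC)cc(C)cc1Oc1c(OCOC)cc(OC)cc1COC(C)=O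
F6 | step 13 | methyl 2-acetoxy-6-[2-acetoxy-6-(acetoxymethyl)-4-methoxyphenoxy]-4-methylbenzoate | COC(=O)c1c(OC(C)=O)cc(C)cc1Oc1c(OC(C)=O)cc(OC)cc1COC(C)=O
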